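Retrosynthesis: cut the C8–O ester bond (side-chain acid), then C11=C13 and the O6–C12 lactone bond, then C10–CH3 (back to an enol triflate), then C2–C3 of the ten-membered ring.
Enabling feature: ring atoms C10=C1–C2–C3–C4=C5 (C1=C10 Z, C4=C5 E) form a 1,5-diene, so the ten-membered ring C1–C10 is the [3,3] product of a six-membered ring C5–C6–C7–C8–C9–C10 carrying a vinyl group and an oxygen on C10 and a cis isopropenyl group on C5.
Forward order of rings: cyclohexene C5–C10 first (ring-closing metathesis of a glucose-derived 1,7-diene), ten-membered ring second (oxy-Cope ring expansion with triflate trapping), γ-lactone third (oxidation of the O6/O12 diol), then the C8 ester chain.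
Stereochemistry: C6, C8 and C9 are C2, C4 and C5 of D-glucose; C7 comes from convex-face hydrogenation of a C3-branched furanose (allo); the chain stereocentre comes from (R)-2-methylsuccinic acid 4-tert-butyl ester; both ring alkene geometries come from the chair of the [3,3] shift.
Protecting groups: O12, O9, O6 and O8 are each capped when they are the only free hydroxyl (O8 is the furanose ring oxygen), so lactonisation, C8 acylation and C9 release need no regioselective step.

Key step: step 20

Remark: germacrane numbering is used for all carbocycles (ring C1–C10; C11 and C12 are the two arm carbons on C7, C12 being the oxygenated terminus; C13 is the exocyclic methylene). "Lower face" is the face of the six-membered ring that carries the C6–C9 substituents. Anomeric, C11/C12-epimeric and E/Z mixtures are carried on unseparated and their open centres are left unspecified in the SMILES.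
Remark: (R)-2-methylsuccinic acid 4-tert-butyl ester is taken as a purchasable building block.

Step 1
Reactants: 1 diacetone-D-glucose
Product: 2 1,2:5,6-di-O-isopropylidene-α-D-ribo-hexofuranos-3-ulose
Conditions: Dess–Martin periodinane, CH2Cl2, rt
Reagents that add atoms: none
Why: Dess–Martin oxidation of the only free hydroxyl (O3) should give the 3-ketone without touching either acetonide, and no stereocentre is made.

Step 2
Reactants: 2 3-ulose
Product: 3 exocyclic enoate (E/Z mixture)
Conditions: (EtO)2P(O)CH2CO2Et, NaH, THF, 0 °C → rt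
Reagents that add atoms: triethyl phosphonoacetate CCOC(=O)CP(=O)(OCC)OCC
Why: Horner–Wadsworth–Emmons olefination of the ketone with the stabilised phosphonate anion should install the two-carbon arm (future C11 and C12), and the alkene geometry is irrelevant because it is hydrogenated next.

Step 3
Reactants: 3 exocyclic enoate
Product: 4 3-deoxy-3-C-(2-ethoxy-2-oxoethyl)-1,2:5,6-di-O-isopropylidene-α-D-allofuranose
Conditions: H2 (1 atm), Pd/C, EtOAc, rt
Reagents that add atoms: none
Why: Heterogeneous catalytic hydrogenation should deliver hydrogen to the convex face of the cis-fused furanose–dioxolane bicycle, away from the 1,2-acetonide, so the arm ends on the acetonide face and C3 (the future C7) gets the allo configuration.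

Step 4
Reactants: 4 allo ester
Product: 5 3-deoxy-3-C-(2-hydroxyethyl)-1,2:5,6-di-O-isopropylidene-α-D-allofuranose
Conditions: LiAlH4, THF, 0 °C
Reagents that add atoms: none
Why: Hydride reduction of the ester should give the primary alcohol (future O12) while both acetals are inert to LiAlH4.

Step 5
Reactants: 5 primary alcohol
Product: 6 TBDPS ether of 5
Conditions: TBDPSCl, imidazole, DMF, rt
Reagents that add atoms: tert-butyl(chloro)diphenylsilane CC(C)(C)[Si](Cl)(c1ccccc1)c1ccccc1
Why: Silylation of the only hydroxyl should give an ether that survives the later acid, base and organometallic steps and is removed by fluoride.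

Step 6
Reactants: 6 TBDPS ether
Product: 7 5,6-diol (1,2-acetonide kept)
Conditions: AcOH/H2O (7:3), 40 °C
Reagents that add atoms: none
Why: Acid-catalysed acetal hydrolysis is selective for the terminal 5,6-dioxolane, because the 1,2-acetonide is a cis-fused anomeric acetal that is cleaved far more slowly in dilute acetic acid.

Step 7
Reactants: 7 5,6-diol
Product: 9 5,6-epoxide, via primary tosylate 8 (not isolated)
Conditions: TsCl, pyridine, 0 °C; then K2CO3, MeOH, rt
Reagents that add atoms: none
Why: Sulfonylation selects the primary O6 hydroxyl and the C5 alkoxide then closes the epoxide by intramolecular Williamson displacement at C6, so the C5 configuration is retained.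

Step 8
Reactants: 9 5,6-epoxide
Product: 10 allylic alcohol (hept-6-enofuranose, free 5-OH)
Conditions: Me3S+ I−, n-BuLi, THF, −10 °C → rt
Reagents that add atoms: trimethylsulfonium iodide C[S+](C)C.[I-]
Why: The sulfonium ylide attacks the terminal epoxide carbon and the betaine loses dimethyl sulfide by elimination (one-carbon homologation of an epoxide to an allylic alcohol), which leaves C5 untouched and turns C6, the future C10, into a vinyl carbon.

Step 9
Reactants: 10 allylic alcohol
Product: 11 5-O-(2-naphthylmethyl) ether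
Conditions: NaH, 2-(bromomethyl)naphthalene, Bu4NI (cat.), DMF, 0 °C → rt
Reagents that add atoms: 2-(bromomethyl)naphthalene BrCc1ccc2ccccc2c1
Why: Williamson etherification of the only free hydroxyl puts an acid-stable, DDQ-labile group on O5 (the future O9) and blocks pyranose formation in the next steps.

Step 10
Reactants: 11 5-O-NAP ether
Product: 12 methyl furanoside with free 2-OH (α/β mixture)
Conditions: p-TsOH·H2O (cat.), MeOH, 50 °C
Reagents that add atoms: methanol CO
Why: Acid-catalysed transacetalisation in methanol (Fischer glycosidation conditions) should exchange the 1,2-acetonide for a methyl furanoside and free O2, the future O6, as the only hydroxyl.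

Step 11
Reactants: 12 methyl furanoside
Product: 13 2-O-triisopropylsilyl methyl furanoside
Conditions: TIPSOTf, 2,6-lutidine, CH2Cl2, 0 °C → rt
Reagents that add atoms: triisopropylsilyl trifluoromethanesulfonate CC(C)[Si](C(C)C)(C(C)C)OS(=O)(=O)C(F)(F)F
Why: Silylation with the reactive silyl triflate should cap the hindered secondary O2 with a group chosen for its resistance to acid and to base-induced migration.

Step 12
Reactants: 13 2-O-TIPS methyl furanoside
Product: 14 lactol (anomeric mixture)
Conditions: 1 M aq. HCl, THF, 50 °C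
Reagents that add atoms: water O
Why: Aqueous acid hydrolysis of the furanoside acetal should release the lactol while the silyl and naphthylmethyl ethers, which tolerate dilute acid, stay in place.

Step 13
Reactants: 14 lactol
Product: 15 acyclic 1,7-diene with free O4-H (future O8-H)
Conditions: Ph3PCH3Br, KOtBu, THF, 0 °C → rt
Reagents that add atoms: methyltriphenylphosphonium bromide C[P+](c1ccccc1)(c1ccccc1)c1ccccc1.[Br-]
Why: Wittig methylenation of the open-chain aldehyde tautomer of the lactol should give the terminal alkene and free the former ring oxygen O4, the future O8, as the only hydroxyl.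

Step 14
Reactants: 15 acyclic 1,7-diene
Product: 16 all-cis cyclohexenol (ring C5–C10, C5=C10)
Conditions: second-generation Grubbs catalyst (H2IMes)(PCy3)Cl2Ru=CHPh (5 mol %), CH2Cl2, 40 °C
Reagents that add atoms: none
Why: Ring-closing metathesis of the 1,7-diene with loss of ethene should close the six-membered ring, a closure well known for sugar-derived dienes that carry allylic oxygen substituents and a free hydroxyl.

Step 15
Reactants: 16 cyclohexenol
Product: 17 lower-face epoxy alcohol
Conditions: VO(acac)2 (cat.), t-BuOOH, CH2Cl2, rt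
Reagents that add atoms: tert-butyl hydroperoxide CC(C)(C)OO
Why: In this hydroxyl-directed vanadium-catalysed epoxidation the vanadium alkoxide of the axial lower-face C8 hydroxyl (homoallylic to C10) should deliver the peroxide oxygen to the lower face of C5=C10, which sets both new centres cis to the C8 oxygen while undirected oxidation is slow.

Step 16
Reactants: 17 epoxy alcohol
Product: 18 8-O-(3,4-dimethoxybenzyl) epoxide
Conditions: NaH, 3,4-dimethoxybenzyl chloride, Bu4NI (cat.), THF/DMF, 0 °C
Reagents that add atoms: 3,4-dimethoxybenzyl chloride COc1ccc(CCl)cc1OC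
Why: Williamson etherification of the C8 alkoxide, which cannot open the epoxide because it sits on the same face as the epoxide oxygen, should install the most DDQ-labile of the arylmethyl groups on O8.

Step 17
Reactants: 18 DMB-protected epoxide; 19 isopropenylmagnesium bromide
Product: 20 trans-2-isopropenyl secondary alcohol (isopropenyl at C5 upper face, OH at C10 lower face)
Conditions: 19, CuBr·SMe2 (cat.), THF, −40 → 0 °C
Reagents that add atoms: none
Why: Copper-catalysed Grignard opening of the epoxide follows the trans-diaxial (Fürst–Plattner) rule, and in the half-chair that keeps the C7 arm equatorial and lets the axial C8 ether oxygen share magnesium with the epoxide oxygen the axial attack falls on C5 (flanked by the less electron-withdrawing silyl ether) from the upper face, which sets the isopropenyl group trans to the lower-face C10 hydroxyl.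

Step 18
Reactants: 20 secondary C10 alcohol
Product: 21 C10 ketone
Conditions: Dess–Martin periodinane, CH2Cl2, 0 °C → rt
Reagents that add atoms: none
Why: Dess–Martin oxidation of the hindered secondary alcohol should give the ketone under non-basic conditions that neither epimerise C5 nor move the isopropenyl double bond into conjugation.

Step 19
Reactants: 21 C10 ketone; 22 vinylmagnesium bromide
Product: 23 cis-1-vinyl-2-isopropenylcyclohexanol (vinyl upper face, OH lower face)
Conditions: 22, CeCl3, THF, −78 °C
Reagents that add atoms: none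
Why: In this 1,2-addition of the weakly basic vinylcerium reagent the lower face of the carbonyl is closed by the syn-axial C6 and C8 oxygens in one chair and by the axial C9 alkoxy group (Felkin–Anh) in the other, so the vinyl group should enter from the upper face, cis to the isopropenyl group, and leave the C10 hydroxyl on the lower face.

Step 20
Reactants: 23 cis-1-vinyl-2-isopropenylcyclohexanol
Product: 26 ten-membered enol triflate, via potassium alkoxide 24 (not isolated), via potassium enolate 25 (not isolated)
Conditions: KH, THF, 0 → 60 °C; then PhNTf2, −78 → 0 °C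
Reagents that add atoms: N-phenylbis(trifluoromethanesulfonimide) O=S(=O)(N(c1ccccc1)S(=O)(=O)C(F)(F)F)C(F)(F)F
Why: KH forms the C10 potassium alkoxide 24, and the oxido group drives a concerted [3,3] shift in which C2 bonds to C3 while C5–C10 breaks; this is the anionic oxy-Cope rearrangement, the known ring expansion of 1,2-dialkenylcyclohexanols to cyclodec-5-enone enolates with trapping of the enolate in the same flask. The ten-membered ring therefore arises by four-atom ring expansion through a six-membered chair transition state and not by end-to-end closure, and enolate 25 is formed regiospecifically at C10=C1 and triflated on oxygen by PhNTf2. No stereocentre is created (C5 and C10 become trigonal); what the step must control is the geometry of the two new alkenes, and this is fixed by the reacting chair: with the vinyl group equatorial and the isopropenyl and oxido groups axial on the cyclohexane (chair A), C9 is axial and the oxido group and C6 are equatorial in the Cope chair, which places C2 cis to C9 at C1=C10 and makes C4=C5 E. Chair A should be favoured because it keeps the C7 arm equatorial and the bulky C6 silyloxy group anti to the isopropenyl group, because it gathers O8, O9 and the oxido oxygen on the lower face where they can share the potassium ion (hence no crown ether), and because the oxido group generally prefers the pseudo-equatorial site of the Cope chair. The C6–C9 stereocentres are spectators, and the absence of a proton source keeps the enolate from equilibrating before it is trapped.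

Step 21
Reactants: 26 enol triflate
Product: 27 (1(10)Z,4E)-10-methyl diene
Conditions: MeMgBr, Fe(acac)3 (cat.), THF/NMP, −30 → 0 °C
Reagents that add atoms: methylmagnesium bromide C[Mg]Br
Why: Iron-catalysed cross-coupling of an alkenyl triflate with a methyl Grignard reagent (Kumada-type) should replace the triflate by methyl with retention of the alkene geometry, so the C10 methyl and the Z alkene arise without an olefination.

Step 22
Reactants: 27 10-methyl diene
Product: 28 6,12-diol
Conditions: Bu4NF, THF, rt
Reagents that add atoms: none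
Why: Fluoride-induced Si–O cleavage should remove both silyl ethers (O6 and O12) and leave the two arylmethyl ethers untouched.

Step 23
Reactants: 28 6,12-diol
Product: 30 cis-fused 6,12-lactone, via lactol 29 (not isolated)
Conditions: TEMPO (cat.), PhI(OAc)2, CH2Cl2, rt
Reagents that add atoms: none
Why: The oxoammonium oxidant selects the primary alcohol, the aldehyde is captured by the C6 hydroxyl as a lactol and this is oxidised on to the γ-lactone (oxidative lactonisation of a 1,4-diol), and because O8 is blocked only the 6,12-lactone can form.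

Step 24
Reactants: 30 lactone
Product: 33 α-methylene lactone, via Mannich base 31 (not isolated), via trimethylammonium iodide 32 (not isolated)
Conditions: LiN(iPr)2, THF, −78 °C; CH2=NMe2+ I−, −78 °C → rt; MeI, MeOH; NaHCO3 (aq), CH2Cl2
Reagents that add atoms: N,N-dimethylmethyleneiminium iodide C=[N+](C)C.[I-]
Why: In this Eschenmoser α-methylenation the lactone lithium enolate is aminomethylated, the Mannich base is quaternised and Hofmann-type elimination gives the exocyclic alkene, the C11 centre being lost on elimination and no leaving group sitting β to the enolate carbon.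

Step 25
Reactants: 33 α-methylene lactone
Product: 34 C8 alcohol (O9 still protected)
Conditions: DDQ (1.2 equiv), CH2Cl2/pH 7 buffer, 0 °C
Reagents that add atoms: none
Why: Oxidative cleavage of the electron-rich 3,4-dimethoxybenzyl ether by DDQ (benzylic hydride abstraction, then hydrolysis) is much faster than that of the 2-naphthylmethyl ether, so only O8 should be freed under neutral conditions.

Step 26
Reactants: 35 (R)-2-methylsuccinic acid 4-tert-butyl ester
Product: 36 tert-butyl (3R)-4-hydroxy-3-methylbutanoate
Conditions: BH3·SMe2, THF, 0 °C → rt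
Reagents that add atoms: none
Why: Borane reduces the free carboxylic acid much faster than the tert-butyl ester (chemoselective borane reduction) and does not touch the stereocentre.

Step 27
Reactants: 36 hydroxy ester; 37 octadecanoyl chloride
Product: 38 tert-butyl (3R)-3-methyl-4-(octadecanoyloxy)butanoate
Conditions: 37, pyridine, DMAP (cat.), CH2Cl2, 0 °C → rt
Reagents that add atoms: none
Why: Acylation of the primary alcohol with the acid chloride under nucleophilic catalysis should give the stearate.

Step 28
Reactants: 38 tert-butyl ester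
Product: 39 (3R)-3-methyl-4-(octadecanoyloxy)butanoic acid
Conditions: CF3CO2H, CH2Cl2, rt
Reagents that add atoms: none
Why: Acidolysis of the tert-butyl ester through the tert-butyl cation should free the acid without cleaving the primary stearate.

Step 29
Reactants: 34 C8 alcohol; 39 side-chain acid
Product: 40 9-O-(2-naphthylmethyl) ether of the target
Conditions: 39, EDC·HCl, DMAP, CH2Cl2, 0 °C → rt
Reagents that add atoms: none
Why: Steglich esterification (carbodiimide activation, DMAP acyl transfer) acylates the only free hydroxyl, so no regiochemical choice or acyl migration arises, and the acid's stereocentre is β to the carboxyl and cannot epimerise.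

Step 30
Reactants: 40 O9-protected target
Product: 41 target
Conditions: DDQ (3 equiv), CH2Cl2/H2O (10:1), rt
Reagents that add atoms: none
Why: DDQ oxidation of the naphthylmethyl ether at its benzylic carbon should free O9 under neutral conditions that leave the ester, the α-methylene lactone and the diene intact.

Compound list

1 | 1,2:5,6-di-O-isopropylidene-α-D-glucofuranose (diacetone-D-glucose) | O1[C@H]2[C@H](OC(C)(C)O2)[C@@H](O)[C@H]1[C@H]1COC(C)(C)O1 | starting material
2 | 1,2:5,6-di-O-isopropylidene-α-D-ribo-hexofuranos-3-ulose | O1[C@H]2[C@H](OC(C)(C)O2)C(=O)[C@H]1[C@H]1COC(C)(C)O1 | intermediate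
3 | ethyl 2-(3-deoxy-1,2:5,6-di-O-isopropylidene-α-D-ribo-hexofuranos-3-ylidene)acetate, E/Z mixture | O1[C@H]2[C@H](OC(C)(C)O2)C(=CC(=O)OCC)[C@H]1[C@H]1COC(C)(C)O1 | intermediate
4 | 3-deoxy-3-C-(2-ethoxy-2-oxoethyl)-1,2:5,6-di-O-isopropylidene-α-D-allofuranose (arm cis to the 1,2-acetonide) | O1[C@H]2[C@H](OC(C)(C)O2)[C@H](CC(=O)OCC)[C@H]1[C@H]1COC(C)(C)O1 | intermediate
5 | 3-deoxy-3-C-(2-hydroxyethyl)-1,2:5,6-di-O-isopropylidene-α-D-allofuranose | O1[C@H]2[C@H](OC(C)(C)O2)[C@H](CCO)[C@H]1[C@H]1COC(C)(C)O1 | intermediate
6 | 3-C-[2-(tert-butyldiphenylsilyloxy)ethyl]-3-deoxy-1,2:5,6-di-O-isopropylidene-α-D-allofuranose | O1[C@H]2[C@H](OC(C)(C)O2)[C@H](CCO[Si](c3ccccc3)(c3ccccc3)C(C)(C)C)[C@H]1[C@H]1COC(C)(C)O1 | intermediate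
7 | 3-C-[2-(tert-butyldiphenylsilyloxy)ethyl]-3-deoxy-1,2-O-isopropylidene-α-D-allofuranose (5,6-diol) | O1[C@H]2[C@H](OC(C)(C)O2)[C@H](CCO[Si](c3ccccc3)(c3ccccc3)C(C)(C)C)[C@H]1[C@H](O)CO | intermediate
8 | 6-O-(4-methylphenylsulfonyl) derivative of 7 | O1[C@H]2[C@H](OC(C)(C)O2)[C@H](CCO[Si](c3ccccc3)(c3ccccc3)C(C)(C)C)[C@H]1[C@H](O)COS(=O)(=O)c1ccc(C)cc1 | intermediate (not isolated)
9 | 5,6-anhydro-3-C-[2-(tert-butyldiphenylsilyloxy)ethyl]-3-deoxy-1,2-O-isopropylidene-α-D-allofuranose | O1[C@H]2[C@H](OC(C)(C)O2)[C@H](CCO[Si](c3ccccc3)(c3ccccc3)C(C)(C)C)[C@H]1[C@H]1CO1 | intermediate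
10 | 3-C-[2-(tert-butyldiphenylsilyloxy)ethyl]-3,6,7-trideoxy-1,2-O-isopropylidene-α-D-allo-hept-6-enofuranose (free 5-OH) | O1[C@H]2[C@H](OC(C)(C)O2)[C@H](CCO[Si](c3ccccc3)(c3ccccc3)C(C)(C)C)[C@H]1[C@H](O)C=C | intermediate
11 | 5-O-(2-naphthylmethyl) ether of 10 | O1[C@H]2[C@H](OC(C)(C)O2)[C@H](CCO[Si](c3ccccc3)(c3ccccc3)C(C)(C)C)[C@H]1[C@H](OCc1ccc2ccccc2c1)C=C | intermediate
12 | methyl 3-C-[2-(tert-butyldiphenylsilyloxy)ethyl]-3,6,7-trideoxy-5-O-(2-naphthylmethyl)-D-allo-hept-6-enofuranoside, α/β mixture, free 2-OH | O1C(OC)[C@H](O)[C@H](CCO[Si](c3ccccc3)(c3ccccc3)C(C)(C)C)[C@H]1[C@H](OCc1ccc2ccccc2c1)C=C | intermediate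
13 | 2-O-triisopropylsilyl ether of 12 | O1C(OC)[C@H](O[Si](C(C)C)(C(C)C)C(C)C)[C@H](CCO[Si](c3ccccc3)(c3ccccc3)C(C)(C)C)[C@H]1[C@H](OCc1ccc2ccccc2c1)C=C | intermediate
14 | 3-C-[2-(tert-butyldiphenylsilyloxy)ethyl]-3,6,7-trideoxy-5-O-(2-naphthylmethyl)-2-O-triisopropylsilyl-D-allo-hept-6-enofuranose (lactol, anomeric mixture) | O1C(O)[C@H](O[Si](C(C)C)(C(C)C)C(C)C)[C@H](CCO[Si](c3ccccc3)(c3ccccc3)C(C)(C)C)[C@H]1[C@H](OCc1ccc2ccccc2c1)C=C | intermediate
15 | acyclic 1,7-diene CH2=CH–CH(OTIPS)–CH(CH2CH2OTBDPS)–CH(OH)–CH(ONAP)–CH=CH2 with the four stereocentres of 14 (D-allo; future C6–C9) | C=C[C@H](O[Si](C(C)C)(C(C)C)C(C)C)[C@H](CCO[Si](c1ccccc1)(c1ccccc1)C(C)(C)C)[C@H](O)[C@H](OCc1ccc2ccccc2c1)C=C | intermediate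
16 | cyclohexene (ring C5–C10, C5=C10) with 6-OTIPS, 7-(2-TBDPSO-ethyl), 8-OH and 9-ONAP all on the lower face | C1=C[C@H](O[Si](C(C)C)(C(C)C)C(C)C)[C@H](CCO[Si](c2ccccc2)(c2ccccc2)C(C)(C)C)[C@H](O)[C@@H]1OCc1ccc2ccccc2c1 | intermediate
17 | 5,10-epoxide of 16, epoxide oxygen on the lower face (cis to the C6–C9 substituents) | O1[C@@H]2[C@H]1[C@H](O[Si](C(C)C)(C(C)C)C(C)C)[C@H](CCO[Si](c3ccccc3)(c3ccccc3)C(C)(C)C)[C@H](O)[C@@H]2OCc1ccc2ccccc2c1 | intermediate
18 | 8-O-(3,4-dimethoxybenzyl) ether of 17 | O1[C@@H]2[C@H]1[C@H](O[Si](C(C)C)(C(C)C)C(C)C)[C@H](CCO[Si](c3ccccc3)(c3ccccc3)C(C)(C)C)[C@H](OCc3ccc(OC)c(OC)c3)[C@@H]2OCc1ccc2ccccc2c1 | intermediate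
19 | isopropenylmagnesium bromide | CC(=C)[Mg]Br | starting material
20 | cyclohexan-10-ol with 5-isopropenyl on the upper face, 10-OH on the lower face, and lower-face 6-OTIPS, 7-(2-TBDPSO-ethyl), 8-ODMB, 9-ONAP | O[C@@H]1[C@@H](C(C)=C)[C@H](O[Si](C(C)C)(C(C)C)C(C)C)[C@H](CCO[Si](c2ccccc2)(c2ccccc2)C(C)(C)C)[C@H](OCc2ccc(OC)c(OC)c2)[C@@H]1OCc1ccc2ccccc2c1 | intermediate
21 | 10-ketone of 20 | O=C1[C@@H](C(C)=C)[C@H](O[Si](C(C)C)(C(C)C)C(C)C)[C@H](CCO[Si](c2ccccc2)(c2ccccc2)C(C)(C)C)[C@H](OCc2ccc(OC)c(OC)c2)[C@@H]1OCc1ccc2ccccc2c1 | intermediate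
22 | vinylmagnesium bromide | C=C[Mg]Br | starting material
23 | 10-vinyl tertiary alcohol: vinyl on the upper face cis to the 5-isopropenyl group, 10-OH on the lower face, other substituents as in 20 | O[C@]1(C=C)[C@@H](C(C)=C)[C@H](O[Si](C(C)C)(C(C)C)C(C)C)[C@H](CCO[Si](c2ccccc2)(c2ccccc2)C(C)(C)C)[C@H](OCc2ccc(OC)c(OC)c2)[C@@H]1OCc1ccc2ccccc2c1 | intermediate
24 | potassium alkoxide of 23 | [K+].[O-][C@]1(C=C)[C@@H](C(C)=C)[C@H](O[Si](C(C)C)(C(C)C)C(C)C)[C@H](CCO[Si](c2ccccc2)(c2ccccc2)C(C)(C)C)[C@H](OCc2ccc(OC)c(OC)c2)[C@@H]1OCc1ccc2ccccc2c1 | intermediate (not isolated)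
25 | potassium enolate of the ring-expanded ketone: ten-membered ring, O–C10=C1 with C2 cis to C9, 4E, substituents as in 26 | CC(C)[Si](C(C)C)(C(C)C)O[C@H]1/C=C(\C)CC/C=C(/[O-])[C@@H](OCc2ccc3ccccc3c2)[C@@H](OCc2ccc(OC)c(OC)c2)[C@H]1CCO[Si](c1ccccc1)(c1ccccc1)C(C)(C)C.[K+] | intermediate (not isolated)
26 | ten-membered enol triflate: 10-OTf, C1=C10 with C2 cis to C9 (the ring geometry of the target's Z alkene, formally E because of the triflate oxygen), 4-methyl 4E alkene, 6-OTIPS, 7-(2-TBDPSO-ethyl), 8-ODMB, 9-ONAP, C6–C9 configured as in the target | CC(C)[Si](C(C)C)(C(C)C)O[C@H]1/C=C(\C)CC/C=C(/OS(=O)(=O)C(F)(F)F)[C@@H](OCc2ccc3ccccc3c2)[C@@H](OCc2ccc(OC)c(OC)c2)[C@H]1CCO[Si](c1ccccc1)(c1ccccc1)C(C)(C)C | intermediate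
27 | 10-methyl analogue of 26, (1(10)Z,4E)-diene | CC(C)[Si](C(C)C)(C(C)C)O[C@H]1/C=C(\C)CC/C=C(/C)[C@@H](OCc2ccc3ccccc3c2)[C@@H](OCc2ccc(OC)c(OC)c2)[C@H]1CCO[Si](c1ccccc1)(c1ccccc1)C(C)(C)C | intermediate
28 | diol from 27 with free 6-OH and 12-OH | O[C@H]1/C=C(\C)CC/C=C(/C)[C@@H](OCc2ccc3ccccc3c2)[C@@H](OCc2ccc(OC)c(OC)c2)[C@H]1CCO | intermediate
29 | lactol: C12 hemiacetal closed on O6, cis-fused, C12 epimers | C1C(O)O[C@H]2/C=C(\C)CC/C=C(/C)[C@@H](OCc3ccc4ccccc4c3)[C@@H](OCc3ccc(OC)c(OC)c3)[C@@H]12 | intermediate (not isolated)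
30 | cis-fused γ-lactone O6–C12(=O)–C11H2–C7 with 8-ODMB and 9-ONAP | C1C(=O)O[C@H]2/C=C(\C)CC/C=C(/C)[C@@H](OCc3ccc4ccccc4c3)[C@@H](OCc3ccc(OC)c(OC)c3)[C@@H]12 | intermediate
31 | 11-(dimethylaminomethyl) lactone (Mannich base, C11 epimers) | CN(C)CC1C(=O)O[C@H]2/C=C(\C)CC/C=C(/C)[C@@H](OCc3ccc4ccccc4c3)[C@@H](OCc3ccc(OC)c(OC)c3)[C@@H]12 | intermediate (not isolated)
32 | N-methyl quaternary ammonium iodide of 31 | C[N+](C)(C)CC1C(=O)O[C@H]2/C=C(\C)CC/C=C(/C)[C@@H](OCc3ccc4ccccc4c3)[C@@H](OCc3ccc(OC)c(OC)c3)[C@@H]12.[I-] | intermediate (not isolated)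
33 | α-methylene lactone (C11=C13) with 8-ODMB and 9-ONAP | C=C1C(=O)O[C@H]2/C=C(\C)CC/C=C(/C)[C@@H](OCc3ccc4ccccc4c3)[C@@H](OCc3ccc(OC)c(OC)c3)[C@@H]12 | intermediate
34 | 8-hydroxy α-methylene lactone with 9-ONAP | C=C1C(=O)O[C@H]2/C=C(\C)CC/C=C(/C)[C@@H](OCc3ccc4ccccc4c3)[C@@H](O)[C@@H]12 | intermediate
35 | (R)-2-methylsuccinic acid 4-tert-butyl ester, (2R)-4-tert-butoxy-2-methyl-4-oxobutanoic acid | CC(C)(C)OC(=O)C[C@@H](C)C(=O)O | starting material
36 | tert-butyl (3R)-4-hydroxy-3-methylbutanoate | CC(C)(C)OC(=O)C[C@@H](C)CO | intermediate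
37 | octadecanoyl chloride | CCCCCCCCCCCCCCCCCC(=O)Cl | starting material
38 | tert-butyl (3R)-3-methyl-4-(octadecanoyloxy)butanoate | CC(C)(C)OC(=O)C[C@@H](C)COC(=O)CCCCCCCCCCCCCCCCC | intermediate
39 | (3R)-3-methyl-4-(octadecanoyloxy)butanoic acid | OC(=O)C[C@@H](C)COC(=O)CCCCCCCCCCCCCCCCC | intermediate
40 | 9-O-(2-naphthylmethyl) ether of the target | C=C1C(=O)O[C@H]2/C=C(\C)CC/C=C(/C)[C@@H](OCc3ccc4ccccc4c3)[C@@H](OC(=O)C[C@@H](C)COC(=O)CCCCCCCCCCCCCCCCC)[C@@H]12 | intermediate
41 | (1(10)Z,4E,6S,7S,8S,9R)-9-hydroxy-8-{[(3R)-3-methyl-4-(octadecanoyloxy)butanoyl]oxy}germacra-1(10),4,11(13)-trien-12,6-olide | C=C1C(=O)O[C@H]2/C=C(\C)CC/C=C(/C)[C@@H](O)[C@@H](OC(=O)C[C@@H](C)COC(=O)CCCCCCCCCCCCCCCCC)[C@@H]12 | target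

Total steps: 30. Longest linear sequence: 27 (steps 1–25, 29, 30); the side-chain acid takes 3 steps (26–28).

Steps most likely to fail

Step 20. The rearrangement may pass through the other chair (vinyl axial, isopropenyl and oxido groups equatorial on the cyclohexane), which becomes competitive if the lower-face oxygens of chair A repel one another instead of sharing the potassium ion; that path gives the 1(10)E,4Z geometry. Migration of the C6 silyl group to the C10 alkoxide would in addition stop the rearrangement. The fallback runs the ring expansion on a substrate in which O6 is tied to the arm as a small cyclic acetal, so that O6, O8 and O10 are three ether or alkoxide donors on one face and no silyl group is near the alkoxide. Starting from 23, Bu4NF removes both silyl groups to give the triol F1. TEMPO with PhI(OAc)2 (1 equiv) oxidises the primary alcohol and the aldehyde closes on O6 (O8 being blocked) to the hydroxy lactol F2. MeOH with pyridinium p-toluenesulfonate gives the cyclic methyl acetal F3. KH followed by PhNTf2 gives the enol triflate F4, and MeMgBr with Fe(acac)3 gives the methyl diene F5. Pyridinium p-toluenesulfonate in wet acetone then returns lactol 29, which is oxidised to 30 under the conditions of step 23.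

Step 15. Oxygen delivery from the homoallylic C8 hydroxyl may be slow, because the lower face is flanked by the C6 and C9 ethers and the alkene is deactivated by two allylic oxygens; undirected attack on the open upper face would then erode the facial selectivity. The fallback is a halohydrin route that uses the open face for the electrophile instead. Starting from 16, Ac2O in pyridine gives the acetate F6. NBS in aqueous THF forms the bromonium ion on the upper face, and it is opened from the lower face at C10 with help of the neighbouring acetate to give the bromohydrin F7 (bromine at C5 on the upper face, hydroxyl at C10 on the lower face; acetyl migration between O8 and O10 is harmless). K2CO3 in MeOH removes the acetate and closes the lower-face epoxide, returning 17.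

Step 19. The basic alkenyl-metal reagent may enolise the hindered ketone, which would move the isopropenyl double bond into conjugation or expel the C8 ether by β-elimination, or part of the addition may come from the lower face. The fallback adds a smaller and far less basic acetylide and then reduces it. Starting from 21, ethynylmagnesium bromide (HC≡CMgBr) with CeCl3 gives the propargylic alcohol F8, the alkyne entering from the upper face for the same reasons as the vinyl group. Semi-hydrogenation of the terminal alkyne (H2, Pd/CaCO3 poisoned with Pb(OAc)2, quinoline) returns 23.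

Further compounds

F1 | step 20 | triol from 23: free 6-OH, 12-OH and tertiary 10-OH, 8-ODMB, 9-ONAP, vinyl and isopropenyl as in 23 | O[C@]1(C=C)[C@@H](C(C)=C)[C@H](O)[C@H](CCO)[C@H](OCc2ccc(OC)c(OC)c2)[C@@H]1OCc1ccc2ccccc2c1
F2 | step 20 | hydroxy lactol: C12 hemiacetal closed on O6 (cis-fused five-membered ring, C12 epimers), tertiary 10-OH free | O[C@]1(C=C)[C@@H](C(C)=C)[C@@H]2OC(O)C[C@@H]2[C@H](OCc2ccc(OC)c(OC)c2)[C@@H]1OCc1ccc2ccccc2c1
F3 | step 20 | cyclic methyl acetal of F2 (12-OMe, C12 epimers) | O[C@]1(C=C)[C@@H](C(C)=C)[C@@H]2OC(OC)C[C@@H]2[C@H](OCc2ccc(OC)c(OC)c2)[C@@H]1OCc1ccc2ccccc2c1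
F4 | step 20 | ten-membered enol triflate carrying the 6,12-cyclic methyl acetal, alkene geometry as in 26 | C1C(OC)O[C@H]2/C=C(\C)CC/C=C(/OS(=O)(=O)C(F)(F)F)[C@@H](OCc3ccc4ccccc4c3)[C@@H](OCc3ccc(OC)c(OC)c3)[C@@H]12
F5 | step 20 | 10-methyl (1(10)Z,4E)-diene carrying the 6,12-cyclic methyl acetal | C1C(OC)O[C@H]2/C=C(\C)CC/C=C(/C)[C@@H](OCc3ccc4ccccc4c3)[C@@H](OCc3ccc(OC)c(OC)c3)[C@@H]12
F6 | step 15 | 8-O-acetate of 16 | C1=C[C@H](O[Si](C(C)C)(C(C)C)C(C)C)[C@H](CCO[Si](c2ccccc2)(c2ccccc2)C(C)(C)C)[C@H](OC(C)=O)[C@@H]1OCc1ccc2ccccc2c1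
F7 | step 15 | bromohydrin: 5-Br on the upper face, 10-OH on the lower face, 8-OAc | O[C@@H]1[C@@H](Br)[C@H](O[Si](C(C)C)(C(C)C)C(C)C)[C@H](CCO[Si](c2ccccc2)(c2ccccc2)C(C)(C)C)[C@H](OC(C)=O)[C@@H]1OCc1ccc2ccccc2c1
F8 | step 19 | 10-ethynyl tertiary alcohol (ethynyl upper face, 10-OH lower face), otherwise as 23 | O[C@]1(C#C)[C@@H](C(C)=C)[C@H](O[Si](C(C)C)(C(C)C)C(C)C)[C@H](CCO[Si](c2ccccc2)(c2ccccc2)C(C)(C)C)[C@H](OCc2ccc(OC)c(OC)c2)[C@@H]1OCc1ccc2ccccc2c1
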